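**Strategy.** Everything rests on cutting ring C from ring A at two bonds at once: O1–C8a and C4–C4a. Because C8a and C4a are neighbouring ring-A carbons, they are generated together as an aryne, and the 5-OMOM group beside C4a steers the incoming oxygen to C8a. The partner is the silyl-masked anti-aldol adduct of a chiral glycolate lactone, which already holds O1, C2, C3 and C4 with the (2R,3R) centres set. Fluoride liberates aryne and alkoxide together; the alkoxide adds and the resulting aryl anion closes ring C on the lactone carbonyl. The lactone acetal also protects O3 and falls off with the MOM groups in the last step.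

Key step: step 8

Remark: chromanone numbering (O1, C2, C3, C4, C4a, C5–C8, C8a) is used throughout; (5S,6S)-5,6-dimethoxy-5,6-dimethyl-1,4-dioxan-2-one (11) and 4-(methoxymethoxy)benzaldehyde (12) are taken as purchasable, and the aldol of 11 is assumed to follow the usual sense for this auxiliary (anti, attack opposite the axial 5-methoxy group).

**Step 1**
Reactants: 1 5-methoxybenzene-1,3-diol (5-methoxyresorcinol)
Product: 2 3-methoxy-5-(methoxymethoxy)phenol
Conditions: MOMCl (1.0 equiv), K2CO3, acetone, 0 °C to rt; recovered 1 recycled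
Reagents that add atoms: chloromethyl methyl ether (MOMCl), COCCl
Why: Williamson-type O-alkylation of one of two equivalent phenols, so only the degree of alkylation has to be controlled and the mono-ether should be separable from diol and bis-ether.

**Step 2**
Reactants: 2 3-methoxy-5-(methoxymethoxy)phenol
Product: 3 3-methoxy-5-(methoxymethoxy)phenyl N,N-diethylcarbamate
Conditions: Et2NCOCl, K2CO3, MeCN, reflux
Reagents that add atoms: N,N-diethylcarbamoyl chloride, CCN(CC)C(=O)Cl
Why: O-carbamoylation of the remaining phenol installs the directing group for both later directed ortho-metalations and is orthogonal to the MOM ether.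

**Step 3**
Reactants: 3 3-methoxy-5-(methoxymethoxy)phenyl N,N-diethylcarbamate
Product: 5 5-methoxy-3-(methoxymethoxy)-2-(trimethylsilyl)phenyl N,N-diethylcarbamate, via aryllithium 4 (not isolated)
Conditions: s-BuLi, TMEDA, THF, −78 °C; then TMSCl, −78 °C to rt
Reagents that add atoms: chlorotrimethylsilane, C[Si](C)(C)Cl
Why: Directed ortho-metalation should occur at the position flanked by the carbamate and the chelating OMOM group in preference to the carbamate/OMe position, and TMSCl traps aryllithium 4.

**Step 4**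
Reactants: 5 5-methoxy-3-(methoxymethoxy)-2-(trimethylsilyl)phenyl N,N-diethylcarbamate
Product: 8 5-methoxy-3-(methoxymethoxy)-6-(3-methylbut-2-en-1-yl)-2-(trimethylsilyl)phenyl N,N-diethylcarbamate, via aryllithium 6 (not isolated), via arylcopper 7 (not isolated)
Conditions: s-BuLi, TMEDA, THF, −78 °C; CuBr·SMe2, −78 to −40 °C; prenyl bromide, −40 to 0 °C
Reagents that add atoms: 1-bromo-3-methylbut-2-ene (prenyl bromide), CC(C)=CCBr
Why: A second directed ortho-metalation takes the only position left beside the carbamate (the silyl group blocks the other), and transmetalation to copper should suppress anionic ortho-Fries migration and direct allylic substitution to the primary carbon of prenyl bromide.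

**Step 5**
Reactants: 8 5-methoxy-3-(methoxymethoxy)-6-(3-methylbut-2-en-1-yl)-2-(trimethylsilyl)phenyl N,N-diethylcarbamate
Product: 9 5-methoxy-3-(methoxymethoxy)-6-(3-methylbut-2-en-1-yl)-2-(trimethylsilyl)phenol
Conditions: LiAlH4, THF, 0 °C to reflux; aqueous potassium sodium tartrate work-up
Reagents that add atoms: none
Why: Reductive cleavage of the aryl O-carbamate by hydride attack at the carbamoyl carbon frees the phenol, while MOM ether, aryl–silicon bond and trisubstituted alkene are inert and the non-acidic work-up avoids protodesilylation.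

**Step 6**
Reactants: 9 5-methoxy-3-(methoxymethoxy)-6-(3-methylbut-2-en-1-yl)-2-(trimethylsilyl)phenol
Product: 10 5-methoxy-3-(methoxymethoxy)-6-(3-methylbut-2-en-1-yl)-2-(trimethylsilyl)phenyl trifluoromethanesulfonate
Conditions: PhNTf2, DBU, MeCN, rt to 40 °C
Reagents that add atoms: N-phenylbis(trifluoromethanesulfonimide), O=S(=O)(N(c1ccccc1)S(=O)(=O)C(F)(F)F)C(F)(F)F
Why: O-sulfonylation of the phenoxide under amine-base conditions gives the ortho-silylaryl triflate (aryne precursor) without acid that could remove the silyl or MOM group.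

**Step 7**
Reactants: 11 (5S,6S)-5,6-dimethoxy-5,6-dimethyl-1,4-dioxan-2-one; 12 4-(methoxymethoxy)benzaldehyde
Product: 15 (3R,5S,6S)-5,6-dimethoxy-3-{(R)-[4-(methoxymethoxy)phenyl][(trimethylsilyl)oxy]methyl}-5,6-dimethyl-1,4-dioxan-2-one, via lithium enolate 13 (not isolated), via lithium aldolate 14 (not isolated)
Conditions: LiN(SiMe3)2, THF, −78 °C; 12, −78 °C; TMSCl, −78 to −20 °C; pH 7 buffer work-up
Reagents that add atoms: chlorotrimethylsilane, C[Si](C)(C)Cl
Why: Anti-selective lithium-enolate aldol reaction (Zimmerman–Traxler chair with the ring-fixed enolate geometry) in which the aldehyde should approach the enolate face opposite the axial 5-methoxy group, setting C3 (R) and the carbinol carbon (R), and aldolate 14 is trapped as its silyl ether.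

**Step 8**
Reactants: 10 5-methoxy-3-(methoxymethoxy)-6-(3-methylbut-2-en-1-yl)-2-(trimethylsilyl)phenyl trifluoromethanesulfonate; 15 (3R,5S,6S)-5,6-dimethoxy-3-{(R)-[4-(methoxymethoxy)phenyl][(trimethylsilyl)oxy]methyl}-5,6-dimethyl-1,4-dioxan-2-one
Product: 20 (2R,3R)-7-methoxy-5-(methoxymethoxy)-3-{[(2S)-2-methoxy-3-oxobutan-2-yl]oxy}-2-[4-(methoxymethoxy)phenyl]-8-(3-methylbut-2-en-1-yl)-2,3-dihydro-4H-chromen-4-one, via aryne 16 (not isolated), via cesium alkoxide 17 (not isolated), via aryl anion 18 (not isolated), via hemiketal alkoxide 19 (not isolated)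
Conditions: 15 (1.3 equiv), CsF (4 equiv), 18-crown-6, THF, 0 °C to rt
Reagents that add atoms: none
Why: Proposed new method: fluoride removes the O-silyl group of 15 and triggers 1,2-elimination of 10, so that cesium alkoxide 17 and aryne 16 meet in a flask that holds no O–H; the alkoxide adds to the aryne carbon that bore the triflate (C8a), the aryl anion 18 thus placed at C4a attacks the lactone carbonyl, the dioxanone opens to hemiketal alkoxide 19, and loss of methoxide leaves the ketone C4 and an α-keto ketal on O3. The closest known reaction type is the fluoride-mediated annulation of arynes with salicylate esters to xanthones (oxygen addition to the aryne, then intramolecular acyl substitution by the aryl anion), which has not been shown for an aliphatic alkoxide carrying a lactone. Ring C is the only ring closed, by 6-exo-trig attack of the C4a anion on the lactone C=O. No stereocentre is created: C2 and C3 come from 15 unchanged because no bond to either is broken, and the trans-diequatorial product is also the thermodynamically preferred epimer at C3. The step needs the oxygen to enter at C8a and not at C4a, which the inductively withdrawing 5-OMOM group beside C4a should secure by distorting the aryne toward attack at the distal carbon and by stabilising the anion ortho to itself, against only a modest steric cost from the 8-prenyl group. It also needs acyl capture to outrun protonation of 18, which the silyl mask (no proton on oxygen), the aprotic medium and the activated acetal-ester carbonyl held in six-ring reach are meant to ensure.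

**Step 9**
Reactants: 20 (2R,3R)-7-methoxy-5-(methoxymethoxy)-3-{[(2S)-2-methoxy-3-oxobutan-2-yl]oxy}-2-[4-(methoxymethoxy)phenyl]-8-(3-methylbut-2-en-1-yl)-2,3-dihydro-4H-chromen-4-one
Product: 21 (2R,3R)-3,5-dihydroxy-2-(4-hydroxyphenyl)-7-methoxy-8-(3-methylbut-2-en-1-yl)-2,3-dihydro-4H-chromen-4-one
Conditions: 3 M aq. HCl, MeOH, 40 °C
Reagents that add atoms: none
Why: Acid-catalysed acetal cleavage should remove both MOM ethers and the α-keto ketal on O3 in one operation without touching C2 or C3, and no free phenol stands beside the prenyl group, so chroman formation is excluded.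

**Compound list**
1 | 5-methoxybenzene-1,3-diol | COc1cc(O)cc(O)c1 | starting material
2 | 3-methoxy-5-(methoxymethoxy)phenol | COCOc1cc(O)cc(OC)c1 | intermediate
3 | 3-methoxy-5-(methoxymethoxy)phenyl N,N-diethylcarbamate | CCN(CC)C(=O)Oc1cc(OC)cc(OCOC)c1 | intermediate
4 | [2-(diethylcarbamoyloxy)-4-methoxy-6-(methoxymethoxy)phenyl]lithium | [Li]c1c(OC(=O)N(CC)CC)cc(OC)cc1OCOC | intermediate
5 | 5-methoxy-3-(methoxymethoxy)-2-(trimethylsilyl)phenyl N,N-diethylcarbamate | CCN(CC)C(=O)Oc1cc(OC)cc(OCOC)c1[Si](C)(C)C | intermediate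
6 | [2-(diethylcarbamoyloxy)-6-methoxy-4-(methoxymethoxy)-3-(trimethylsilyl)phenyl]lithium | [Li]c1c(OC)cc(OCOC)c([Si](C)(C)C)c1OC(=O)N(CC)CC | intermediate
7 | [2-(diethylcarbamoyloxy)-6-methoxy-4-(methoxymethoxy)-3-(trimethylsilyl)phenyl]copper | [Cu]c1c(OC)cc(OCOC)c([Si](C)(C)C)c1OC(=O)N(CC)CC | intermediate
8 | 5-methoxy-3-(methoxymethoxy)-6-(3-methylbut-2-en-1-yl)-2-(trimethylsilyl)phenyl N,N-diethylcarbamate | CCN(CC)C(=O)Oc1c(CC=C(C)C)c(OC)cc(OCOC)c1[Si](C)(C)C | intermediate
9 | 5-methoxy-3-(methoxymethoxy)-6-(3-methylbut-2-en-1-yl)-2-(trimethylsilyl)phenol | COCOc1cc(OC)c(CC=C(C)C)c(O)c1[Si](C)(C)C | intermediate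
10 | 5-methoxy-3-(methoxymethoxy)-6-(3-methylbut-2-en-1-yl)-2-(trimethylsilyl)phenyl trifluoromethanesulfonate | COCOc1cc(OC)c(CC=C(C)C)c(OS(=O)(=O)C(F)(F)F)c1[Si](C)(C)C | intermediate
11 | (5S,6S)-5,6-dimethoxy-5,6-dimethyl-1,4-dioxan-2-one | O=C1CO[C@](C)(OC)[C@@](C)(OC)O1 | starting material
12 | 4-(methoxymethoxy)benzaldehyde | COCOc1ccc(C=O)cc1 | starting material
13 | lithium enolate of 11 (lithium (5S,6S)-5,6-dimethoxy-5,6-dimethyl-5,6-dihydro-1,4-dioxin-2-olate) | [Li]OC1=CO[C@](C)(OC)[C@@](C)(OC)O1 | intermediate
14 | lithium (R)-[(2R,5S,6S)-5,6-dimethoxy-5,6-dimethyl-3-oxo-1,4-dioxan-2-yl][4-(methoxymethoxy)phenyl]methanolate | O=C1[C@@H]([C@H](O[Li])c2ccc(OCOC)cc2)O[C@](C)(OC)[C@@](C)(OC)O1 | intermediate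
15 | (3R,5S,6S)-5,6-dimethoxy-3-{(R)-[4-(methoxymethoxy)phenyl][(trimethylsilyl)oxy]methyl}-5,6-dimethyl-1,4-dioxan-2-one | O=C1[C@@H]([C@H](O[Si](C)(C)C)c2ccc(OCOC)cc2)O[C@](C)(OC)[C@@](C)(OC)O1 | intermediate
16 | 5-methoxy-3-(methoxymethoxy)-6-(3-methylbut-2-en-1-yl)benzyne (1,2-didehydrobenzene) | COCOC1=CC(OC)=C(CC=C(C)C)C#C1 | intermediate
17 | cesium alkoxide formed from 15 by loss of the silyl group | O=C1[C@@H]([C@H]([O-])c2ccc(OCOC)cc2)O[C@](C)(OC)[C@@](C)(OC)O1.[Cs+] | intermediate
18 | aryl ether of 17 with 16, carrying cesium on the ring carbon between the ether oxygen and the OMOM group | O=C1[C@@H]([C@H](Oc2c([Cs])c(OCOC)cc(OC)c2CC=C(C)C)c2ccc(OCOC)cc2)O[C@](C)(OC)[C@@](C)(OC)O1 | intermediate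
19 | ring-closed chromanone whose O3 carries the opened diacetal chain ending in a cesium hemiketal alkoxide | COc1cc(OCOC)c2c(c1CC=C(C)C)O[C@H](c1ccc(OCOC)cc1)[C@@H](O[C@](C)(OC)[C@@](C)(OC)[O-])C2=O.[Cs+] | intermediate
20 | (2R,3R)-7-methoxy-5-(methoxymethoxy)-3-{[(2S)-2-methoxy-3-oxobutan-2-yl]oxy}-2-[4-(methoxymethoxy)phenyl]-8-(3-methylbut-2-en-1-yl)-2,3-dihydro-4H-chromen-4-one | COc1cc(OCOC)c2c(c1CC=C(C)C)O[C@H](c1ccc(OCOC)cc1)[C@@H](O[C@](C)(OC)C(C)=O)C2=O | intermediate
21 | (2R,3R)-3,5-dihydroxy-2-(4-hydroxyphenyl)-7-methoxy-8-(3-methylbut-2-en-1-yl)-2,3-dihydro-4H-chromen-4-one | COc1cc(O)c2c(c1CC=C(C)C)O[C@H](c1ccc(O)cc1)[C@@H](O)C2=O | target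

**Totals.** Total step count: 9. Longest linear sequence: 8 steps (steps 1 to 6, then 8 and 9); step 7 is the one-step side branch.

**Steps most likely to fail**

Step 8 (proposed new method). The aryl anion may be protonated, by the C3–H of its own side chain or by traces of water, before it reaches the lactone carbonyl. The cesium alkoxide may also fragment by retro-aldol cleavage before an aryne is available, and the product may suffer base-induced opening of ring C with loss of the C2 configuration. The fallback uses known chemistry only, sets out from 10 and comes back at 21. The aryne from 10 (CsF, THF, sealed tube, heat) is generated in the presence of acetic acid; the known insertion of an aryne into the C–O bond of a carboxylic acid, with the same sense of addition, should give 1-[2-hydroxy-4-methoxy-6-(methoxymethoxy)-3-(3-methylbut-2-en-1-yl)phenyl]ethan-1-one F1. O-alkylation (NaH, MOMCl) should give 1-[4-methoxy-2,6-bis(methoxymethoxy)-3-(3-methylbut-2-en-1-yl)phenyl]ethan-1-one F2. Claisen–Schmidt condensation with 12 (KOH, EtOH) should give (E)-1-[4-methoxy-2,6-bis(methoxymethoxy)-3-(3-methylbut-2-en-1-yl)phenyl]-3-[4-(methoxymethoxy)phenyl]prop-2-en-1-one F3. Juliá–Colonna epoxidation (poly-L-leucine, urea–H2O2, DBU, THF; the catalyst enantiomer is chosen for the (2R,3S)-epoxide, and the nucleophilic oxidant spares the prenyl alkene) should give [(2R,3S)-3-[4-(methoxymethoxy)phenyl]oxiran-2-yl][4-methoxy-2,6-bis(methoxymethoxy)-3-(3-methylbut-2-en-1-yl)phenyl]methanone F4. Aqueous HCl in MeOH should then remove the three MOM groups and let the freed 2'-phenol open the epoxide at the benzylic carbon with inversion, giving 21 directly.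

Step 3. Lithiation may be shared between the carbamate/OMOM position and the carbamate/OMe position, so the silyl group could enter at the wrong site. The fallback sets out from 1 and comes back at 5, and makes the site unambiguous by symmetry. Double carbamoylation of 1 (Et2NCOCl, K2CO3, MeCN) should give 5-methoxy-1,3-phenylene bis(N,N-diethylcarbamate) F5. Lithiation between the two carbamates (s-BuLi, TMEDA, THF, −78 °C) and TMSCl should give 5-methoxy-2-(trimethylsilyl)-1,3-phenylene bis(N,N-diethylcarbamate) F6. Cleavage of one of the two equivalent carbamates with one equivalent of MeLi (statistical, bis-carbamate recycled) should give 3-hydroxy-5-methoxy-2-(trimethylsilyl)phenyl N,N-diethylcarbamate F7. O-alkylation with MOMCl and K2CO3 should then give 5.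

Step 4. The doubly flanked aryl organometallic may alkylate slowly, attack the tertiary end of the allylic bromide, or undergo ortho-Fries migration of the carbamoyl group on warming. The fallback sets out from 5 and comes back at 8, and separates carbon–carbon bond formation from installation of the trisubstituted alkene. Aryllithium 6 is quenched at −78 °C with allyl bromide, a fast and regiochemically neutral electrophile, to give 5-methoxy-3-(methoxymethoxy)-6-(prop-2-en-1-yl)-2-(trimethylsilyl)phenyl N,N-diethylcarbamate F8. Olefin cross-metathesis with excess 2-methylbut-2-ene and second-generation Grubbs catalyst (CH2Cl2, 40 °C) should convert F8 into 8.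

**Further compounds**
F1 | step 8 | 1-[2-hydroxy-4-methoxy-6-(methoxymethoxy)-3-(3-methylbut-2-en-1-yl)phenyl]ethan-1-one | CC(=O)c1c(O)c(CC=C(C)C)c(OC)cc1OCOC
F2 | step 8 | 1-[4-methoxy-2,6-bis(methoxymethoxy)-3-(3-methylbut-2-en-1-yl)phenyl]ethan-1-one | CC(=O)c1c(OCOC)c(CC=C(C)C)c(OC)cc1OCOC
F3 | step 8 | (E)-1-[4-methoxy-2,6-bis(methoxymethoxy)-3-(3-methylbut-2-en-1-yl)phenyl]-3-[4-(methoxymethoxy)phenyl]prop-2-en-1-one | COc1cc(OCOC)c(C(=O)/C=C/c2ccc(OCOC)cc2)c(OCOC)c1CC=C(C)C
F4 | step 8 | [(2R,3S)-3-[4-(methoxymethoxy)phenyl]oxiran-2-yl][4-methoxy-2,6-bis(methoxymethoxy)-3-(3-methylbut-2-en-1-yl)phenyl]methanone | COc1cc(OCOC)c(C(=O)[C@@H]2O[C@H]2c2ccc(OCOC)cc2)c(OCOC)c1CC=C(C)C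
F5 | step 3 | 5-methoxy-1,3-phenylene bis(N,N-diethylcarbamate) | CCN(CC)C(=O)Oc1cc(OC)cc(OC(=O)N(CC)CC)c1
F6 | step 3 | 5-methoxy-2-(trimethylsilyl)-1,3-phenylene bis(N,N-diethylcarbamate) | CCN(CC)C(=O)Oc1cc(OC)cc(OC(=O)N(CC)CC)c1[Si](C)(C)C
F7 | step 3 | 3-hydroxy-5-methoxy-2-(trimethylsilyl)phenyl N,N-diethylcarbamate | CCN(CC)C(=O)Oc1cc(OC)cc(O)c1[Si](C)(C)C
F8 | step 4 | 5-methoxy-3-(methoxymethoxy)-6-(prop-2-en-1-yl)-2-(trimethylsilyl)phenyl N,N-diethylcarbamate | CCN(CC)C(=O)Oc1c(CC=C)c(OC)cc(OCOC)c1[Si](C)(C)C
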